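Product in Sunday's flask reads 82.7% after 6.00 h and 81.6% after 10.0 h. Thursday's flask, with twice the protic impurity, reads 68.3% after 20.0 h.

| flask | solid substrate | protic impurity | free catalyst | remark | time |
|---|---|---|---|---|---|
| Sunday's | 0.80 M | 0.16 M | 40 mM | the very flask that is asked about, followed so far |  |
| Thursday's | 0.80 M | 0.32 M | 40 mM | run made earlier |  |
| flask | 0.80 M | 0.160 M | 40 mM |  | 30 h |

| run | time / h | product / % |
|---|---|---|
| Sunday's | 0.667 | 17.5 |
| Sunday's | 1.00 | 29.6 |
| Sunday's | 1.50 | 48.8 |
| Sunday's | 2.50 | 70.7 |
| Sunday's | 4.00 | 80.2 |
| Sunday's | 6.00 | 82.7 |
| Sunday's | 10.0 | 81.6 |
| Thursday's | 3.00 | 66.0 |
| Thursday's | 6.00 | 68.8 |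
| Thursday's | 10.0 | 68.3 |
| Thursday's | 12.0 | 68.2 |
| Thursday's | 15.0 | 68.4 |
| Thursday's | 20.0 | 68.3 |

(each reading ± 0.5 percentage points)

- solid, in amounts per volume of the solution: solid substrate
- the earlier runs were read with a standard deviation of 0.5 percentage points
- at the start none of the solid substrate is in solution

1. the product standing at 30 h, as a percentage of the solid substrate charged
2. the change that raises the amount of product at 30 h, in percent of the solid substrate charged most ("none" if none brings more than 2 percentage points) (south-east / north-west / south / none)
3. amount of product at 30 h, in percent of the solid substrate charged, after south

- south-east: doubling the solubility of the solid substrate, all else as stated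
- north-west: doubling the amount of free catalyst, all else as stated
- south: doubling the dissolution coefficient of the solid substrate, all else as stated

Two chemists dispute these plateaus. The first holds a titration view, with the protic impurity as limiting reagent of a side route: each impurity takes one substrate, so product is charge minus impurity. That gives 80.0% for Sunday's flask and 60.0% for Thursday's, which is lower than Thursday's reading, and more catalyst earns nothing.

The second holds a race. Catalyst and impurity compete for dissolved substrate, so impurity survives. Take the substrate missing from Sunday's plateau of 0.657 M as impurity consumed; that leaves 0.0172 M of it. From this comes a = 0.295 M, the capture constant, the product made while c(protic impurity) falls by a factor e. Thursday's plateau gives a as 0.347 M, so a as read carries that spread.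

In this view product equals charge minus impurity consumed, with the impurity left being its charge times exp(−product/a). Product stands on both sides, so one iterates. My own reckoning doubles a with the catalyst and starts from the plateau: 0.692 M, then 0.689 M, a gain of 4 percentage points.

The forecast sides with the race: 82% (81% to 83%), best north-west, after south 82% (80% to 85%), with selectivity depending “not on how fast or how much substrate dissolves”.

The flask gives 82.1%, best north-west at 4 points, against −0.84 points for south-east and −0.52 points for south, and 81.6% after south.

    starting material + free catalyst → catalyst intermediate (k = 0.671 /M/min)
    catalyst intermediate → free catalyst + product (k = 0.513 /min)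
    solid substrate ⇌ starting material, rate k3*(cs3 - [starting material]) while solid is left; crystals form when [starting material] > cs3 (solubility = 0.550 M, k = 0.0307 /min)
    starting material + protic impurity → quenched substrate (k = 0.0477 /M/min)
    2 catalyst intermediate → spent catalyst (k = 0.539 /M/min)

At 0.557 h in this flask, the catalyst step used starting material 3.3 times as fast as the quench. Read with a, Sunday's plateau left 10.8% of the impurity, but this flask holds 17%; the gap of 9.86 mM is of like size to the 10.1 mM of catalyst in spent catalyst.

With 2.0 M of solid substrate, at 0.0800 equiv of impurity, the titration view's region, the first pass gives 1.84 M and the rule with a returns 92.0%. That flask gives 90.7%, with 0.019% of the impurity left.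

The readings were generated by integration on assumed constants, and the scatter is random.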